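## Retrosynthetic overview

1. The C6–C7 and C6'–C7' bonds are cut (Suzuki–Miyaura) to give enol triflates 11 (ring A) and 23 (ring B) and the C22 nonaene bis(pinacol boronate) 27, made from crocetindial.
2. Each triflate goes back through a 2,2,6-trimethylcyclohexanone (C5 methyl by reductive methylation, side chain by Wittig olefination or cross-metathesis) to a 2-(2,2-dimethyl-3-oxocyclohex-4-enyl)acetaldehyde: 4 for ring A, its antipode 13 for ring B.
3. Feature used: the stereocentre of each ring (C2 in ring A, C2' in ring B) sits beside quaternary C1/C1' and bears two two-carbon branches, the ring segment C3–C4 and the CH2–CH= root of the side chain. Once C4–C5 is cut, both branches are CH2CHO groups and the centre is an achiral CH(CH2CHO)2 carbon. Because the rings are antipodal (2R, 2'S), the two proline enantiomers turn one keto-dialdehyde 2 into both.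
4. Keto-dialdehyde 2 comes from ozonolysis of α-campholenic aldehyde 1, which erases its stereocentre.
5. Ring order: ring A is closed in step 2 and ring B in step 6, independently, each by the aldol condensation; no other ring is formed.

Key step: step 2

Remark 1: ring positions are given in carotenoid numbering (C1 quaternary, C2 stereocentre, C5 methyl-bearing, C6 attached to the chain); compound 1 may be of any enantiomeric composition.
Remark 2: the pairing (R)-proline → 4 and (S)-proline → 13 is the sense predicted by the chair model of step 2. Both antipodes are needed, so a reversed sense would be met by exchanging the two catalysts between steps 2 and 6.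

## Route

Step 1
Reactants: 1 α-campholenic aldehyde
Product: 2 3-(2-methyl-3-oxobutan-2-yl)pentanedial
Conditions: O3, CH2Cl2, −78 °C; then PPh3, −78 °C → rt
Reagents that add atoms: ozone, [O-][O+]=O
Why: Ozonolysis with reductive work-up cleaves the electron-rich trisubstituted ring alkene into a methyl ketone and a second CH2CHO arm, which makes the former stereocentre achiral.

Step 2
Reactants: 2 3-(2-methyl-3-oxobutan-2-yl)pentanedial
Product: 4 (R)-2-(2,2-dimethyl-3-oxocyclohex-4-en-1-yl)acetaldehyde, via ketol 3 (not isolated)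
Conditions: (R)-proline (30 mol%), DMSO (0.05 M, slow addition of 2), 25 °C; then p-TsOH·H2O (30 mol%), 40 °C
Reagents that add atoms: none
Why: Proposed new method: (R)-proline condenses with the only ketone of achiral 2, whose only α-hydrogens are those of the CH3 group (C1 on the other side is quaternary); the enamine carbon (future C5) adds to one of the two enantiotopic formyl carbons (future C4) while the proline CO2H hydrogen-bonds to and protonates that formyl oxygen, hydrolysis gives ketol 3, and the acid then removes water by E1cB to leave the C4=C5 enone. The closest known reaction type is the amino-acid-catalysed desymmetrising intramolecular aldol condensation of prochiral triketones and of 4-substituted heptane-2,6-diones (Hajos–Parrish type); new here are the formyl acceptors and a methyl ketone donor flanked by a quaternary carbon. Ring A (C1–C6) closes by a 6-(enolendo)-exo-trig attack through a chair in which the C4 oxygen is axial and held by the carboxylic acid. The C2 stereocentre is set by the catalyst alone: in that chair the unreacted CH2CHO arm on C2 sits equatorial, away from the axial C4–O···HO2C contact, and with the anti enamine of (R)-proline this picks the arm that leaves C2 as R, the same model that accounts for the sense of the Hajos–Parrish cyclisation. The step needs chemoselectivity and enantiotopic-group selectivity: an enamine formed at a formyl arm has no ring larger than four-membered open to it and is only a resting state, its intermolecular aldol reactions being held back by dilution, while the achiral substrate offers no bias that could oppose the catalyst. The product should not racemise, since C2 is not α to either carbonyl group.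

Step 3
Reactants: 4 (R)-2-(2,2-dimethyl-3-oxocyclohex-4-en-1-yl)acetaldehyde; 5 isopropyltriphenylphosphonium iodide
Product: 7 (5R)-6,6-dimethyl-5-(3-methylbut-2-en-1-yl)cyclohex-2-en-1-one, via ylide 6 (not isolated)
Conditions: 5, KN(SiMe3)2, THF, 0 °C; then 4, −78 °C → 0 °C
Reagents that add atoms: none
Why: Wittig olefination; the non-stabilised ylide should react with the unhindered aldehyde far faster than with the conjugated ketone shielded by the gem-dimethyl carbon, and the product alkene has no E/Z issue.

Step 4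
Reactants: 7 (5R)-6,6-dimethyl-5-(3-methylbut-2-en-1-yl)cyclohex-2-en-1-one
Product: 9 (3R)-2,2,6-trimethyl-3-(3-methylbut-2-en-1-yl)cyclohexan-1-one (both C6 epimers), via lithium enolate 8 (not isolated)
Conditions: LiBH(s-Bu)3, THF, −78 °C; then MeI, −78 °C → rt
Reagents that add atoms: iodomethane, CI
Why: Conjugate hydride reduction of a β-unsubstituted cyclohexenone followed by C-methylation of the regiodefined enolate (reductive alkylation); the new methyl-bearing centre (C5) forms as a mixture that does not matter because it becomes sp2 in step 5.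

Step 5
Reactants: 9 (3R)-2,2,6-trimethyl-3-(3-methylbut-2-en-1-yl)cyclohexan-1-one
Product: 11 (5R)-2,6,6-trimethyl-5-(3-methylbut-2-en-1-yl)cyclohex-1-en-1-yl trifluoromethanesulfonate, via lithium enolate 10 (not isolated)
Conditions: LiN(i-Pr)2, THF, −78 → 0 °C; then PhNTf2, 0 °C → rt
Reagents that add atoms: N-phenylbis(trifluoromethanesulfonimide), O=S(=O)(N(c1ccccc1)S(=O)(=O)C(F)(F)F)C(F)(F)F
Why: Enol triflation; the ketone has a single α-hydrogen (C5–H, C1 being quaternary), so only the tetrasubstituted C5=C6 enolate can form and O-sulfonylation fixes the ring double bond of the target.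

Step 6
Reactants: 2 3-(2-methyl-3-oxobutan-2-yl)pentanedial
Product: 13 (S)-2-(2,2-dimethyl-3-oxocyclohex-4-en-1-yl)acetaldehyde, via ketol 12 (not isolated)
Conditions: (S)-proline (30 mol%), DMSO (0.05 M, slow addition of 2), 25 °C; then p-TsOH·H2O (30 mol%), 40 °C
Reagents that add atoms: none
Why: Proposed new method: this is the mirror image of step 2, in which the methyl-ketone enamine of (S)-proline attacks the other enantiotopic formyl group through the enantiomeric 6-(enolendo)-exo-trig chair (spectator arm equatorial, formyl oxygen axial and held by the CO2H) and acid-promoted E1cB dehydration gives the enone with C2' as S; the closest known reaction type is again the Hajos–Parrish-type desymmetrising aldol condensation.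

Step 7
Reactants: 13 (S)-2-(2,2-dimethyl-3-oxocyclohex-4-en-1-yl)acetaldehyde; 14 methyltriphenylphosphonium bromide
Product: 16 (5R)-6,6-dimethyl-5-(prop-2-en-1-yl)cyclohex-2-en-1-one, via ylide 15 (not isolated)
Conditions: 14, KN(SiMe3)2, THF, 0 °C; then 13, −78 °C → 0 °C
Reagents that add atoms: none
Why: Wittig methylenation, chemoselective for the aldehyde as in step 3; the descriptor changes to R only through the priority rules, the spatial arrangement being that of 13.

Step 8
Reactants: 16 (5R)-6,6-dimethyl-5-(prop-2-en-1-yl)cyclohex-2-en-1-one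
Product: 18 (3S)-2,2,6-trimethyl-3-(prop-2-en-1-yl)cyclohexan-1-one (both C6 epimers), via lithium enolate 17 (not isolated)
Conditions: LiBH(s-Bu)3, THF, −78 °C; then MeI, −78 °C → rt
Reagents that add atoms: iodomethane, CI
Why: Conjugate reduction and enolate methylation (reductive alkylation) as in step 4; the terminal alkene is inert to the borohydride and the new methyl centre is again inconsequential.

Step 9
Reactants: 19 2-methylidenepropane-1,3-diol
Product: 20 2-methylidenepropane-1,3-diyl bis(tert-butyldimethylsilyl) ether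
Conditions: TBSCl, imidazole, DMF, rt
Reagents that add atoms: tert-butyldimethylsilyl chloride, CC(C)(C)[Si](C)(C)Cl
Why: Standard silylation of two primary alcohols; silyl ethers are chosen because allylic esters would ionise under the later palladium catalysis and fluoride removal at the end spares the polyene.

Step 10
Reactants: 18 (3S)-2,2,6-trimethyl-3-(prop-2-en-1-yl)cyclohexan-1-one; 20 2-methylidenepropane-1,3-diyl bis(tert-butyldimethylsilyl) ether
Product: 21 (3S)-3-{4-[(tert-butyldimethylsilyl)oxy]-3-{[(tert-butyldimethylsilyl)oxy]methyl}but-2-en-1-yl}-2,2,6-trimethylcyclohexan-1-one (both C6 epimers)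
Conditions: second-generation Hoveyda–Grubbs catalyst RuCl2(H2IMes)(=CH-C6H4-2-O-i-Pr) (5 mol%), 20 (4 equiv), CH2Cl2, 40 °C
Reagents that add atoms: none
Why: Olefin cross-metathesis of a terminal alkene with a symmetrical 1,1-disubstituted alkene, which does not homodimerise and is used in excess; the symmetry of 20 means the trisubstituted product has no E/Z issue.

Step 11
Reactants: 21 (3S)-3-{4-[(tert-butyldimethylsilyl)oxy]-3-{[(tert-butyldimethylsilyl)oxy]methyl}but-2-en-1-yl}-2,2,6-trimethylcyclohexan-1-one
Product: 23 (5S)-5-{4-[(tert-butyldimethylsilyl)oxy]-3-{[(tert-butyldimethylsilyl)oxy]methyl}but-2-en-1-yl}-2,6,6-trimethylcyclohex-1-en-1-yl trifluoromethanesulfonate, via lithium enolate 22 (not isolated)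
Conditions: LiN(i-Pr)2, THF, −78 → 0 °C; then PhNTf2, 0 °C → rt
Reagents that add atoms: N-phenylbis(trifluoromethanesulfonimide), O=S(=O)(N(c1ccccc1)S(=O)(=O)C(F)(F)F)C(F)(F)F
Why: Enol triflation as in step 5, with the single α-hydrogen dictating the enolate; the silyl ethers and the side-chain alkene are inert to the amide base.

Step 12
Reactants: 24 crocetindial; 25 bis(4,4,5,5-tetramethyl-1,3,2-dioxaborolan-2-yl)methane
Product: 27 all-E C22 nonaene bis(pinacol boronate), via lithiated diborylmethane 26 (not isolated)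
Conditions: 25 (2.4 equiv), lithium 2,2,6,6-tetramethylpiperidide, THF, 0 °C; then 24, −78 °C → rt, argon, dark
Reagents that add atoms: none
Why: Boron–Wittig olefination; the lithiated geminal bis(boronate) adds to each formyl group and syn elimination of the boron–oxygen pair should give the (E)-alkenyl boronate at both ends (C7=C8 and C7'=C8').

Step 13
Reactants: 23 ring B enol triflate; 27 all-E C22 nonaene bis(pinacol boronate)
Product: 28 ring B–C22 nonaenyl pinacol boronate
Conditions: Pd(OAc)2 (5 mol%), SPhos (10 mol%), K3PO4, THF/H2O, 40 °C, 27 (3 equiv), argon, dark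
Reagents that add atoms: none
Why: Suzuki–Miyaura coupling in which zerovalent palladium inserts into the enol triflate C–O bond and one alkenyl boronate terminus transmetalates with retention of the E geometry; the excess of 27 should favour coupling at one end only, and unreacted 27 is recovered.

Step 14
Reactants: 28 ring B–C22 nonaenyl pinacol boronate; 11 ring A enol triflate
Product: 29 (2R,2'S)-2-(3-methylbut-2-en-1-yl)-2'-{4-[(tert-butyldimethylsilyl)oxy]-3-{[(tert-butyldimethylsilyl)oxy]methyl}but-2-en-1-yl}-β,β-carotene (all-E)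
Conditions: Pd(OAc)2 (5 mol%), SPhos (10 mol%), K3PO4, THF/H2O, 40 °C, 11 (1.5 equiv), argon, dark
Reagents that add atoms: none
Why: Second Suzuki–Miyaura coupling at the remaining boronate terminus forms C6–C7 with retention of alkene geometry; silyl ethers and the prenyl group are inert.

Step 15
Reactants: 29 bis-silyl ether of the target
Product: 30 (2R,2'S)-2'-[4-hydroxy-3-(hydroxymethyl)but-2-en-1-yl]-2-(3-methylbut-2-en-1-yl)-β,β-carotene (all-E), CNP0213288.1
Conditions: Bu4NF, THF, 0 °C → rt, argon, dark
Reagents that add atoms: none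
Why: Fluoride cleavage of the two primary silyl ethers, a desilylation under conditions that leave the polyene and both stereocentres untouched.

## Compound list

1 | α-campholenic aldehyde, 2-(2,2,3-trimethylcyclopent-3-en-1-yl)acetaldehyde (any enantiomeric composition) | CC1=CCC(CC=O)C1(C)C | starting material
2 | 3-(2-methyl-3-oxobutan-2-yl)pentanedial (achiral) | CC(=O)C(C)(C)C(CC=O)CC=O | intermediate
3 | 2-[(1R)-5-hydroxy-2,2-dimethyl-3-oxocyclohexyl]acetaldehyde (carbinol centre unassigned, lost on dehydration) | O=CC[C@H]1CC(O)CC(=O)C1(C)C | intermediate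
4 | (R)-2-(2,2-dimethyl-3-oxocyclohex-4-en-1-yl)acetaldehyde | O=CC[C@H]1CC=CC(=O)C1(C)C | intermediate
5 | isopropyltriphenylphosphonium iodide | CC(C)[P+](c1ccccc1)(c1ccccc1)c1ccccc1.[I-] | starting material
6 | triphenyl(propan-2-ylidene)-λ5-phosphane | CC(C)=P(c1ccccc1)(c1ccccc1)c1ccccc1 | intermediate
7 | (5R)-6,6-dimethyl-5-(3-methylbut-2-en-1-yl)cyclohex-2-en-1-one | CC(C)=CC[C@H]1CC=CC(=O)C1(C)C | intermediate
8 | lithium (5R)-6,6-dimethyl-5-(3-methylbut-2-en-1-yl)cyclohex-1-en-1-olate | CC(C)=CC[C@H]1CCC=C([O-])C1(C)C.[Li+] | intermediate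
9 | (3R)-2,2,6-trimethyl-3-(3-methylbut-2-en-1-yl)cyclohexan-1-one (both C6 epimers) | CC(C)=CC[C@H]1CCC(C)C(=O)C1(C)C | intermediate
10 | lithium (5R)-2,6,6-trimethyl-5-(3-methylbut-2-en-1-yl)cyclohex-1-en-1-olate | CC(C)=CC[C@H]1CCC(C)=C([O-])C1(C)C.[Li+] | intermediate
11 | (5R)-2,6,6-trimethyl-5-(3-methylbut-2-en-1-yl)cyclohex-1-en-1-yl trifluoromethanesulfonate (ring A enol triflate) | CC(C)=CC[C@H]1CCC(C)=C(OS(=O)(=O)C(F)(F)F)C1(C)C | intermediate
12 | 2-[(1S)-5-hydroxy-2,2-dimethyl-3-oxocyclohexyl]acetaldehyde (carbinol centre unassigned, lost on dehydration) | O=CC[C@@H]1CC(O)CC(=O)C1(C)C | intermediate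
13 | (S)-2-(2,2-dimethyl-3-oxocyclohex-4-en-1-yl)acetaldehyde | O=CC[C@@H]1CC=CC(=O)C1(C)C | intermediate
14 | methyltriphenylphosphonium bromide | C[P+](c1ccccc1)(c1ccccc1)c1ccccc1.[Br-] | starting material
15 | methylidenetriphenyl-λ5-phosphane | C=P(c1ccccc1)(c1ccccc1)c1ccccc1 | intermediate
16 | (5R)-6,6-dimethyl-5-(prop-2-en-1-yl)cyclohex-2-en-1-one | C=CC[C@@H]1CC=CC(=O)C1(C)C | intermediate
17 | lithium (5S)-6,6-dimethyl-5-(prop-2-en-1-yl)cyclohex-1-en-1-olate | C=CC[C@@H]1CCC=C([O-])C1(C)C.[Li+] | intermediate
18 | (3S)-2,2,6-trimethyl-3-(prop-2-en-1-yl)cyclohexan-1-one (both C6 epimers) | C=CC[C@@H]1CCC(C)C(=O)C1(C)C | intermediate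
19 | 2-methylidenepropane-1,3-diol | C=C(CO)CO | starting material
20 | 2-methylidenepropane-1,3-diyl bis(tert-butyldimethylsilyl) ether | C=C(CO[Si](C)(C)C(C)(C)C)CO[Si](C)(C)C(C)(C)C | intermediate
21 | (3S)-3-{4-[(tert-butyldimethylsilyl)oxy]-3-{[(tert-butyldimethylsilyl)oxy]methyl}but-2-en-1-yl}-2,2,6-trimethylcyclohexan-1-one (both C6 epimers) | CC(C)(C)[Si](C)(C)OCC(CO[Si](C)(C)C(C)(C)C)=CC[C@@H]1CCC(C)C(=O)C1(C)C | intermediate
22 | lithium (5S)-5-{4-[(tert-butyldimethylsilyl)oxy]-3-{[(tert-butyldimethylsilyl)oxy]methyl}but-2-en-1-yl}-2,6,6-trimethylcyclohex-1-en-1-olate | CC(C)(C)[Si](C)(C)OCC(CO[Si](C)(C)C(C)(C)C)=CC[C@@H]1CCC(C)=C([O-])C1(C)C.[Li+] | intermediate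
23 | (5S)-5-{4-[(tert-butyldimethylsilyl)oxy]-3-{[(tert-butyldimethylsilyl)oxy]methyl}but-2-en-1-yl}-2,6,6-trimethylcyclohex-1-en-1-yl trifluoromethanesulfonate (ring B enol triflate) | CC(C)(C)[Si](C)(C)OCC(CO[Si](C)(C)C(C)(C)C)=CC[C@@H]1CCC(C)=C(OS(=O)(=O)C(F)(F)F)C1(C)C | intermediate
24 | crocetindial, (2E,4E,6E,8E,10E,12E,14E)-2,6,11,15-tetramethylhexadeca-2,4,6,8,10,12,14-heptaenedial | O=C/C(C)=C/C=C/C(C)=C/C=C/C=C(C)/C=C/C=C(C)/C=O | starting material
25 | bis(4,4,5,5-tetramethyl-1,3,2-dioxaborolan-2-yl)methane | CC1(C)OB(CB2OC(C)(C)C(C)(C)O2)OC1(C)C | starting material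
26 | lithium bis(4,4,5,5-tetramethyl-1,3,2-dioxaborolan-2-yl)methanide | [Li+].CC1(C)OB([CH-]B2OC(C)(C)C(C)(C)O2)OC1(C)C | intermediate
27 | 2,2'-[(1E,3E,5E,7E,9E,11E,13E,15E,17E)-3,7,12,16-tetramethyloctadeca-1,3,5,7,9,11,13,15,17-nonaene-1,18-diyl]bis(4,4,5,5-tetramethyl-1,3,2-dioxaborolane) | CC1(C)OB(/C=C/C(C)=C/C=C/C(C)=C/C=C/C=C(C)/C=C/C=C(C)/C=C/B2OC(C)(C)C(C)(C)O2)OC1(C)C | intermediate
28 | 2-[(1E,3E,5E,7E,9E,11E,13E,15E,17E)-18-[(5S)-5-{4-[(tert-butyldimethylsilyl)oxy]-3-{[(tert-butyldimethylsilyl)oxy]methyl}but-2-en-1-yl}-2,6,6-trimethylcyclohex-1-en-1-yl]-3,7,12,16-tetramethyloctadeca-1,3,5,7,9,11,13,15,17-nonaen-1-yl]-4,4,5,5-tetramethyl-1,3,2-dioxaborolane | CC1(C)OB(/C=C/C(C)=C/C=C/C(C)=C/C=C/C=C(C)/C=C/C=C(C)/C=C/C2=C(C)CC[C@@H](CC=C(CO[Si](C)(C)C(C)(C)C)CO[Si](C)(C)C(C)(C)C)C2(C)C)OC1(C)C | intermediate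
29 | (2R,2'S)-2-(3-methylbut-2-en-1-yl)-2'-{4-[(tert-butyldimethylsilyl)oxy]-3-{[(tert-butyldimethylsilyl)oxy]methyl}but-2-en-1-yl}-β,β-carotene (all-E) | CC(C)=CC[C@H]1CCC(C)=C(/C=C/C(C)=C/C=C/C(C)=C/C=C/C=C(C)/C=C/C=C(C)/C=C/C2=C(C)CC[C@@H](CC=C(CO[Si](C)(C)C(C)(C)C)CO[Si](C)(C)C(C)(C)C)C2(C)C)C1(C)C | intermediate
30 | (2R,2'S)-2'-[4-hydroxy-3-(hydroxymethyl)but-2-en-1-yl]-2-(3-methylbut-2-en-1-yl)-β,β-carotene (all-E), CNP0213288.1 | CC(C)=CC[C@H]1CCC(C)=C(/C=C/C(C)=C/C=C/C(C)=C/C=C/C=C(C)/C=C/C=C(C)/C=C/C2=C(C)CC[C@@H](CC=C(CO)CO)C2(C)C)C1(C)C | target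

## Step count and risks

Total step count: 15. Longest linear sequence: 9 steps (1, 6, 7, 8, 10, 11, 13, 14, 15).

**Step 2.** Enamine formation at the hindered methyl ketone may be so slow that intermolecular aldol condensation of the formyl arms takes over. Ring closure may also run through an iminium ion of a formyl arm (Mannich-type addition of the ketone enol, then elimination), which would discriminate poorly between the arms. The sense of induction may also be the reverse of the prediction, which is met by exchanging the catalysts. Fallback (known chemistry): setting out from 2, pyrrolidinium acetate in THF closes the ring without selection, by the ordinary amine-salt-mediated intramolecular aldol condensation of a keto-aldehyde, to racemic 2-(2,2-dimethyl-3-oxocyclohex-4-en-1-yl)acetaldehyde F1. Preparative chromatography on a chiral stationary phase then delivers 4, where the route is rejoined; the antipode 13 is obtained from the same separation.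

**Step 6.** This is the mirror image of step 2 and therefore fails in the same way and to the same degree: slow ketone enamine formation, competing oligomerisation and weak arm discrimination. Fallback (known chemistry): setting out from 2 by way of the racemate F1 described above, condensation with (1R,2R)-N,N'-dimethyl-1,2-diphenylethane-1,2-diamine (Et2O, molecular sieves) gives two diastereomeric aminals. These are (5S)-5-{[(4R,5R)-1,3-dimethyl-4,5-diphenylimidazolidin-2-yl]methyl}-6,6-dimethylcyclohex-2-en-1-one F2 and its (5R)-diastereomer F3, which are separated on silica gel or by crystallisation. Hydrolysis of F2 with dilute aqueous HCl in Et2O returns the route at 13; F3 is set aside.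

**Step 13.** Oxidative addition of the hindered tetrasubstituted enol triflate is slow, so the nonaene bis(boronate) may decay (protodeboronation, oxidation, E/Z drift) during the reaction, and coupling may run on at both termini despite the excess. Fallback: setting out from 24, one equivalent of 26 converts a single formyl group into the alkenyl boronate, giving (2E,4E,6E,8E,10E,12E,14E,16E)-2,6,11,15-tetramethyl-17-(4,4,5,5-tetramethyl-1,3,2-dioxaborolan-2-yl)heptadeca-2,4,6,8,10,12,14,16-octaenal F4, which is easily separated from 24 and 27 by polarity. Suzuki–Miyaura coupling of F4 with 23 can occur at one end only and gives the ring B apo-carotenal (2E,4E,6E,8E,10E,12E,14E,16E)-17-[(5S)-5-{4-[(tert-butyldimethylsilyl)oxy]-3-{[(tert-butyldimethylsilyl)oxy]methyl}but-2-en-1-yl}-2,6,6-trimethylcyclohex-1-en-1-yl]-2,6,11,15-tetramethylheptadeca-2,4,6,8,10,12,14,16-octaenal F5. A second boron–Wittig olefination of F5 with 26 returns the route at 28.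

## Further compounds

F1 | step 2 | racemic 2-(2,2-dimethyl-3-oxocyclohex-4-en-1-yl)acetaldehyde | O=CCC1CC=CC(=O)C1(C)C
F2 | step 6 | (5S)-5-{[(4R,5R)-1,3-dimethyl-4,5-diphenylimidazolidin-2-yl]methyl}-6,6-dimethylcyclohex-2-en-1-one | CN1[C@H](c2ccccc2)[C@@H](c2ccccc2)N(C)C1C[C@@H]1CC=CC(=O)C1(C)C
F3 | step 6 | (5R)-5-{[(4R,5R)-1,3-dimethyl-4,5-diphenylimidazolidin-2-yl]methyl}-6,6-dimethylcyclohex-2-en-1-one | CN1[C@H](c2ccccc2)[C@@H](c2ccccc2)N(C)C1C[C@H]1CC=CC(=O)C1(C)C
F4 | step 13 | (2E,4E,6E,8E,10E,12E,14E,16E)-2,6,11,15-tetramethyl-17-(4,4,5,5-tetramethyl-1,3,2-dioxaborolan-2-yl)heptadeca-2,4,6,8,10,12,14,16-octaenal | O=C/C(C)=C/C=C/C(C)=C/C=C/C=C(C)/C=C/C=C(C)/C=C/B1OC(C)(C)C(C)(C)O1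
F5 | step 13 | (2E,4E,6E,8E,10E,12E,14E,16E)-17-[(5S)-5-{4-[(tert-butyldimethylsilyl)oxy]-3-{[(tert-butyldimethylsilyl)oxy]methyl}but-2-en-1-yl}-2,6,6-trimethylcyclohex-1-en-1-yl]-2,6,11,15-tetramethylheptadeca-2,4,6,8,10,12,14,16-octaenal | O=C/C(C)=C/C=C/C(C)=C/C=C/C=C(C)/C=C/C=C(C)/C=C/C1=C(C)CC[C@@H](CC=C(CO[Si](C)(C)C(C)(C)C)CO[Si](C)(C)C(C)(C)C)C1(C)C
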